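The numbers in the tables come from a simulation from invented constants; scatter was added.

Read oak and alder at their last time, 60.0 min, which is the 1.0 h asked of Saturday's and Sunday's, and treat each new flask as the nearer old run plus a small correction, since Saturday's lies close to oak and Sunday's close to alder in charged [incoming ligand], with the same [starting complex].

common to all: starting complex 0.028 M
- oak: incoming ligand 0.031 M; run made earlier
- alder: incoming ligand 0.064 M; run made earlier
- Saturday's: incoming ligand 0.0360 M; time 1.0 h
- Sunday's: incoming ligand 0.0730 M; time 1.0 h

| run | time / min | complex with two exchanged / % | complex with one exchanged / % | starting complex / % | complex with three exchanged / % | side product / % |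
|---|---|---|---|---|---|---|
| oak | 3.00 | 1.2 | 6.3 | 90.6 | 0 | 0.6 |
| oak | 10.0 | 9.2 | 13.1 | 73.4 | 0 | 3.4 |
| oak | 15.0 | 11.0 | 10.9 | 67.5 | 1.9 | 4.6 |
| oak | 25.0 | 15.7 | 8.1 | 56.9 | 3.3 | 13.0 |
| oak | 40.0 | 19.4 | 6.6 | 49.0 | 7.5 | 23.6 |
| oak | 50.0 | 17.8 | 3.3 | 44.2 | 8.8 | 25.2 |
| oak | 60.0 | 18.3 | 3.4 | 41.5 | 10.3 | 27.5 |
| alder | 8.00 | 18.3 | 13.2 | 60.3 | 4.0 | 4.5 |
| alder | 15.0 | 24.3 | 8.7 | 44.2 | 10.5 | 13.9 |
| alder | 25.0 | 25.0 | 5.0 | 30.0 | 16.3 | 20.3 |
| alder | 30.0 | 23.5 | 5.0 | 28.1 | 22.8 | 25.7 |
| alder | 40.0 | 19.5 | 4.1 | 21.0 | 28.7 | 29.9 |
| alder | 50.0 | 18.0 | 1.9 | 16.5 | 32.0 | 32.5 |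
| alder | 60.0 | 16.6 | 1.1 | 14.1 | 34.5 | 34.8 |

(each reading ± 1 percentage point)

- a reading or a percentage of complex with one exchanged counts all its forms, free or not

1. which of these there is most of at the end, counted by the starting complex in it, Saturday's (side product / complex with two exchanged / complex with three exchanged / starting complex)
2. which of these there is most of at the end, counted by the starting complex in it, Sunday's (side product / complex with two exchanged / complex with three exchanged / starting complex)
3. final amount of the leader among these, as a percentage of the starting complex charged, in Saturday's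
4. final amount of the leader among these, as a percentage of the starting complex charged, in Sunday's

Oak and alder share their [starting complex], so put the gap between their last readings down to [incoming ligand], and divide:

g = (34.5 % − 10.3 %) / (0.064 M − 0.031 M) = 7.33 M⁻¹

Call g the ligand gain: the fraction of the charge added to complex with three exchanged at that time per molar of extra charged [incoming ligand], read between these two runs, a sensitivity in the usual term. Alder ends with complex with three exchanged and side product level within the scatter of 1 percentage point, so the leader of Sunday's rests on the correction; side product has its own gain of 2.21 M⁻¹, and complex with three exchanged gains faster than side product. Going from alder to Sunday's adds 6.6 points to the one and 2 points to the other: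

Sunday's, complex with three exchanged: 34.5 % + 7.33 M⁻¹ × (0.0730 M − 0.064 M) = 41.1 %

Sunday's, side product: 36.8 %

Make the same move from oak for Saturday's, where starting complex loses 8.30 M⁻¹:

Saturday's, starting complex: 41.5 % − 8.30 M⁻¹ × (0.0360 M − 0.031 M) = 37.3 %

Saturday's, side product: 28.6 %, lower than starting complex.

The forecast names starting complex at 35.5 % for Saturday's and complex with three exchanged at 39 % for Sunday's, saying “Sunday extrapolates to triple about 39, side product about 36, double about 15, so triple leads narrowly.” It names the same leaders as the reckoning above, but with lower amounts.

The flask gives starting complex at 36.3 % in Saturday's and complex with three exchanged at 41.4 % in Sunday's.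

    starting complex + incoming ligand → leaving ligand + complex with one exchanged (k = 0.0190 M⁻¹ s⁻¹)
    leaving ligand + complex with one exchanged → side product (k = 0.0840 M⁻¹ s⁻¹)
    complex with two exchanged + incoming ligand → leaving ligand + complex with three exchanged (k = 0.0180 M⁻¹ s⁻¹)
    crystals ⇌ complex with one exchanged, rate k4*(cs4 - [complex with one exchanged]) while solid is left; crystals form when [complex with one exchanged] > cs4 (solubility = 13.0 mM, k = 0.00750 s⁻¹)
    complex with one exchanged + incoming ligand → leaving ligand + complex with two exchanged (k = 0.0710 M⁻¹ s⁻¹)

Take the difference in charged [incoming ligand] as the main reason for what Sunday's holds: remove that difference and complex with three exchanged falls from 41.4 % to 12.6 %. The ligand gain is a reading of such a difference, and on alder it gave 41.1 % for Sunday's, which ended at 41.4 %. Apply it from oak to the neighbour of Sunday's charged with 0.044 M of [incoming ligand]: the correction gives 19.8 % of complex with three exchanged, and that flask ends with 18.5 %.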